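The C4–C4a (piperidine) and C4a–O (dihydrofuran) bonds at C4a of the hexahydro-β-carboline core are the disconnection on which the route rests. C4a is both the aryl-ether carbon and the carbon β to C3, so it is traced back to the ketone of an indolin-3-one whose quaternary C2 (C9a) already carries the 7-methoxyindol-4-yl group and an N-methylacetamidomethyl arm. In one operation the amide enolate closes the piperidinone onto this ketone, and acid then dehydrates the carbinol, frees the ortho phenol and lets it add to C4a, which fixes C4a from C9a. The precursor is the (R)-N9-Boc pseudoindoxyl with a MOM-masked phenol and an N-tosylindole.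

Key step: step 12

Remarks on the chemistry
- Locants: β-carboline numbering for the core (C1, N2, C3, C4, C4a, C4b–C8a, N9, C9a); primed locants for the 7-methoxyindole. The target is (4aS,9aR); the three rings that share the C4a–C9a bond can only be cis-fused, so C9a defines the whole stereostructure.
- Catalyst: the route is written for the thiourea of step 7, quinidine- or quinine-derived, that delivers nitromethane to the Re face of the ketimine carbon (R at C9a).
- Design of the precursor: the phenol is carried as a MOM ether from step 2 through the enolate stage of step 12. No phenoxide then sits next to the N9-Boc group (to which the carbamate could migrate), only one acidic site consumes base, and the acid that dehydrates the aldol also removes MOM and Boc. This saves a separate phenol deprotection and a separate Boc removal.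
- The free amines 12 and 15 are β-amino ketones that could lose the arm by retro-Mannich cleavage on heating; they are kept cold and taken on without storage.

Step 1
Reactants: 1 3-methoxy-4-nitrophenol
Product: 2 2-bromo-5-methoxy-4-nitrophenol
Conditions: NBS (1.0 equiv), MeCN, 0 °C → rt
Reagents that add atoms: N-bromosuccinimide, O=C1CCC(=O)N1Br
Why: Electrophilic aromatic bromination should go to C6, which is ortho to OH, para to OMe, meta to NO2 and less hindered than C2 between the two oxygens.

Step 2
Reactants: 2 2-bromo-5-methoxy-4-nitrophenol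
Product: 3 1-bromo-4-methoxy-2-(methoxymethoxy)-5-nitrobenzene
Conditions: MOMCl, K2CO3, DMF, 0 °C → rt
Reagents that add atoms: chloromethyl methyl ether, COCCl
Why: Williamson-type O-alkylation of the acidic nitrophenoxide gives an acetal that tolerates Grignard, base, palladium and enolate chemistry and falls off in acid.

Step 3
Reactants: 3 1-bromo-4-methoxy-2-(methoxymethoxy)-5-nitrobenzene
Product: 4 4-bromo-7-methoxy-5-(methoxymethoxy)-1H-indole
Conditions: CH2=CHMgBr (3.5 equiv), THF, −40 °C; aq. NH4Cl
Reagents that add atoms: vinylmagnesium bromide, C=C[Mg]Br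
Why: In the Bartoli indole synthesis the ortho methoxy group promotes the [3,3]-sigmatropic step, which can engage only the free ortho carbon, so Br ends at C4, OMOM at C5 and OMe at C7.

Step 4
Reactants: 4 4-bromo-7-methoxy-5-(methoxymethoxy)-1H-indole
Product: 5 4-bromo-7-methoxy-5-(methoxymethoxy)-1-tosylindole
Conditions: NaH, TsCl, DMF, 0 °C → rt
Reagents that add atoms: p-toluenesulfonyl chloride, Cc1ccc(cc1)S(Cl)(=O)=O
Why: N-sulfonylation of the indolide deactivates this pyrrole ring towards the oxidant of step 6 and the cation of step 12.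

Step 5
Reactants: 5 4-bromo-7-methoxy-5-(methoxymethoxy)-1-tosylindole; 6 1-(tert-butoxycarbonyl)indole-2-boronic acid
Product: 8 4-(1H-indol-2-yl)-7-methoxy-5-(methoxymethoxy)-1-tosylindole, via N-Boc biaryl 7 (not isolated)
Conditions: Pd(OAc)2 (5 mol %), SPhos (10 mol %), K3PO4, THF/H2O, 40 °C; then MeOH, K2CO3, 50 °C
Reagents that add atoms: none
Why: Suzuki–Miyaura coupling with a bulky biarylphosphine should couple the hindered electron-rich bromide before the 2-indolylboronic acid protodeboronates, and mild methanolysis then removes the labile indole N-Boc while the hindered N-tosyl group stays.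

Step 6
Reactants: 8 4-(1H-indol-2-yl)-7-methoxy-5-(methoxymethoxy)-1-tosylindole
Product: 9 2-[7-methoxy-5-(methoxymethoxy)-1-tosylindol-4-yl]-3H-indol-3-one
Conditions: CuCl (10 mol %), pyridine (20 mol %), O2 (1 atm), MeCN, 40 °C
Reagents that add atoms: dioxygen, O=O
Why: Copper-catalysed aerobic C3 oxygenation of a free 2-arylindole proceeds through the 3-hydroperoxy-3H-indole, which loses water in a Kornblum–DeLaMare-type step to the cyclic C-acyl ketimine, while the N-tosylindole is not attacked.

Step 7
Reactants: 9 2-[7-methoxy-5-(methoxymethoxy)-1-tosylindol-4-yl]-3H-indol-3-one; 10 nitromethane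
Product: 11 (R)-2-[7-methoxy-5-(methoxymethoxy)-1-tosylindol-4-yl]-2-(nitromethyl)indolin-3-one
Conditions: MeNO2 (10 equiv), N-[3,5-bis(trifluoromethyl)phenyl]-N'-(9-deoxy-epi-quinidin-9-yl or 9-deoxy-epi-quinin-9-yl)thiourea (10 mol %; the pseudoenantiomer found in a two-run screen to give (R)-11), toluene, −20 °C
Reagents that add atoms: none
Why: In this catalytic asymmetric aza-Henry reaction the quinuclidine forms the nitronate and the thiourea and quinuclidinium N–H hold nitronate and ketimine together, so that addition to the Re face of the C=N carbon should set C9a as R under catalyst control.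

Step 8
Reactants: 11 (R)-2-[7-methoxy-5-(methoxymethoxy)-1-tosylindol-4-yl]-2-(nitromethyl)indolin-3-one
Product: 12 (R)-2-(aminomethyl)-2-[7-methoxy-5-(methoxymethoxy)-1-tosylindol-4-yl]indolin-3-one
Conditions: Zn dust, AcOH/THF, 0 °C → rt
Reagents that add atoms: none
Why: Zinc in acetic acid reduces the aliphatic nitro group to the amine under acidic conditions in which retro-aza-Henry cleavage at C9a cannot start, and the aryl ketone, MOM acetal and sulfonamide are untouched.

Step 9
Reactants: 12 (R)-2-(aminomethyl)-2-[7-methoxy-5-(methoxymethoxy)-1-tosylindol-4-yl]indolin-3-one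
Product: 15 (R)-2-[7-methoxy-5-(methoxymethoxy)-1-tosylindol-4-yl]-2-[(methylamino)methyl]indolin-3-one, via N-benzylidene imine 13 (not isolated), via N-methyliminium triflate 14 (not isolated)
Conditions: PhCHO, MgSO4, CH2Cl2, rt; MeOTf, 0 °C; then H2O/THF, aq. NaHCO3
Reagents that add atoms: methyl trifluoromethanesulfonate, COS(=O)(=O)C(F)(F)F
Why: Mono-N-methylation through the Schiff base (Decker–Forster alkylation) works because the imine nitrogen can take up only one methyl group and hydrolysis of the iminium ion releases the secondary amine, while the hindered vinylogous-amide N9–H is not alkylated at 0 °C.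

Step 10
Reactants: 15 (R)-2-[7-methoxy-5-(methoxymethoxy)-1-tosylindol-4-yl]-2-[(methylamino)methyl]indolin-3-one
Product: 16 (R)-N-{[2-(7-methoxy-5-(methoxymethoxy)-1-tosylindol-4-yl)-3-oxoindolin-2-yl]methyl}-N-methylacetamide
Conditions: Ac2O, Et3N, CH2Cl2, 0 °C
Reagents that add atoms: acetic anhydride, CC(=O)OC(C)=O
Why: N-acylation of the secondary aliphatic amine is selective because N9–H does not react without an acyl-transfer catalyst, and the amide no longer has a lone pair that could trigger retro-Mannich loss of the arm.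

Step 11
Reactants: 16 (R)-N-{[2-(7-methoxy-5-(methoxymethoxy)-1-tosylindol-4-yl)-3-oxoindolin-2-yl]methyl}-N-methylacetamide
Product: 17 tert-butyl (R)-2-[7-methoxy-5-(methoxymethoxy)-1-tosylindol-4-yl]-2-[(N-methylacetamido)methyl]-3-oxoindoline-1-carboxylate
Conditions: Boc2O, DMAP, MeCN, 40 °C
Reagents that add atoms: di-tert-butyl dicarbonate, CC(C)(C)OC(=O)OC(=O)OC(C)(C)C
Why: DMAP-catalysed carbamoylation of the acidic N9–H leaves the tertiary amide alone and turns the vinylogous-amide ketone into an electrophilic aryl ketone for the aldol.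

Step 12
Reactants: 17 tert-butyl (R)-2-[7-methoxy-5-(methoxymethoxy)-1-tosylindol-4-yl]-2-[(N-methylacetamido)methyl]-3-oxoindoline-1-carboxylate
Product: 20 (4aS,9aR)-N1'-tosyl hexacyclic lactam with free N9–H, via aldol carbinol 18 (not isolated), via unsaturated lactam phenol 19 (not isolated)
Conditions: LiN(SiMe3)2 (1.5 equiv), THF, −78 → 0 °C; then HCl (3 M in MeOH), −78 → 50 °C
Reagents that add atoms: none
Why: LiN(SiMe3)2 reversibly enolises the acetamide methyl group, and the enolate carbon adds to the N-Boc-activated indolin-3-one carbonyl in a 6-exo-trig intramolecular amide aldol (C4–C4a) that draws the enolisation forward; the ketone is non-enolisable, the base has no β-hydrogen to reduce it, and retro-aldol can only return 17. Methanolic HCl then protonates the aldolate, cleaves the MOM ether and the Boc group and dehydrates or ionises the tertiary benzylic carbinol 18 to the conjugated lactam 19, and the freed phenol adds to C4a in a 5-exo-trig oxa-Michael closure (C4a–O). The closest known reactions are Camps-type amide-enolate aldol condensations onto aryl ketones and acid-mediated closure of ortho-hydroxyaryl groups onto benzylic indoline cations or unsaturated lactams. C9a controls C4a: the enolate arm can reach the carbonyl only from its own face and the phenol, held on the aryl group at C9a, only from the other, so both new rings are cis-fused to the indoline and C4a should result as S. The step needs C–C bond formation before any oxygen nucleophile is present, which the MOM mask secures, and the N-tosyl group keeps C3' of the methoxyindole from competing for the cation.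

Step 13
Reactants: 20 (4aS,9aR)-N1'-tosyl hexacyclic lactam with free N9–H
Product: 21 (4aS,9aR)-N1'-tosyl hexacyclic amine (N2-methylpiperidine)
Conditions: LiAlH4, THF, 0 → 60 °C
Reagents that add atoms: none
Why: Hydride reduction of the tertiary lactam to the amine runs through the hemiaminal aluminate and the iminium ion; no other carbonyl is present, and any N-tosyl cleavage here only anticipates step 14.

Step 14
Reactants: 21 (4aS,9aR)-N1'-tosyl hexacyclic amine (N2-methylpiperidine)
Product: 22 (4aS,9aR)-hexacyclic amine with free indole N1'–H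
Conditions: Mg turnings, MeOH, rt, sonication
Reagents that add atoms: none
Why: Magnesium in methanol cleaves the indole N–S bond by single-electron reduction, and with the lactam already reduced no β-aryloxy carbonyl unit remains that could open by retro-oxa-Michael reaction.

Step 15
Reactants: 22 (4aS,9aR)-hexacyclic amine with free indole N1'–H
Product: 23 target, (4aS,9aR)-3'-[(dimethylamino)methyl] hexacycle
Conditions: Me2NH (40% aq.), CH2O (37% aq.), AcOH, rt
Reagents that add atoms: formaldehyde, C=O; dimethylamine, CNC
Why: Mannich aminomethylation (gramine synthesis) should occur at C3', the most nucleophilic carbon of the free indole, while aminals at N9 form reversibly and revert on basic work-up.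

Compound list
1 | 3-methoxy-4-nitrophenol | COc1cc(O)ccc1[N+](=O)[O-] | starting material
2 | 2-bromo-5-methoxy-4-nitrophenol | COc1cc(O)c(Br)cc1[N+](=O)[O-] | intermediate
3 | 1-bromo-4-methoxy-2-(methoxymethoxy)-5-nitrobenzene | COCOc1cc(OC)c([N+](=O)[O-])cc1Br | intermediate
4 | 4-bromo-7-methoxy-5-(methoxymethoxy)-1H-indole | COc1cc(OCOC)c(Br)c2cc[nH]c12 | intermediate
5 | 4-bromo-7-methoxy-5-(methoxymethoxy)-1-tosylindole | COc1cc(OCOC)c(Br)c2ccn(S(=O)(=O)c3ccc(C)cc3)c12 | intermediate
6 | 1-(tert-butoxycarbonyl)indole-2-boronic acid | CC(C)(C)OC(=O)n1c(B(O)O)cc2ccccc12 | starting material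
7 | tert-butyl 2-[7-methoxy-5-(methoxymethoxy)-1-tosylindol-4-yl]indole-1-carboxylate (N-Boc biaryl) | COc1cc(OCOC)c(-c2cc3ccccc3n2C(=O)OC(C)(C)C)c2ccn(S(=O)(=O)c3ccc(C)cc3)c12 | intermediate
8 | 4-(1H-indol-2-yl)-7-methoxy-5-(methoxymethoxy)-1-tosylindole | COc1cc(OCOC)c(-c2cc3ccccc3[nH]2)c2ccn(S(=O)(=O)c3ccc(C)cc3)c12 | intermediate
9 | 2-[7-methoxy-5-(methoxymethoxy)-1-tosylindol-4-yl]-3H-indol-3-one | COc1cc(OCOC)c(C2=Nc3ccccc3C2=O)c2ccn(S(=O)(=O)c3ccc(C)cc3)c12 | intermediate
10 | nitromethane | C[N+](=O)[O-] | starting material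
11 | (R)-2-[7-methoxy-5-(methoxymethoxy)-1-tosylindol-4-yl]-2-(nitromethyl)indolin-3-one | COc1cc(OCOC)c(c2ccn(S(=O)(=O)c3ccc(C)cc3)c12)[C@@]1(Nc2ccccc2C1=O)C[N+](=O)[O-] | intermediate
12 | (R)-2-(aminomethyl)-2-[7-methoxy-5-(methoxymethoxy)-1-tosylindol-4-yl]indolin-3-one | COc1cc(OCOC)c(c2ccn(S(=O)(=O)c3ccc(C)cc3)c12)[C@@]1(Nc2ccccc2C1=O)CN | intermediate
13 | (R,E)-2-[(benzylideneamino)methyl]-2-[7-methoxy-5-(methoxymethoxy)-1-tosylindol-4-yl]indolin-3-one (N-benzylidene imine) | COc1cc(OCOC)c(c2ccn(S(=O)(=O)c3ccc(C)cc3)c12)[C@@]1(Nc2ccccc2C1=O)C/N=C/c1ccccc1 | intermediate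
14 | N-benzylidene-N-methyl iminium triflate of 12 (N-methyliminium triflate) | COc1cc(OCOC)c(c2ccn(S(=O)(=O)c3ccc(C)cc3)c12)[C@@]1(Nc2ccccc2C1=O)C[N+](C)=Cc1ccccc1.[O-]S(=O)(=O)C(F)(F)F | intermediate
15 | (R)-2-[7-methoxy-5-(methoxymethoxy)-1-tosylindol-4-yl]-2-[(methylamino)methyl]indolin-3-one | COc1cc(OCOC)c(c2ccn(S(=O)(=O)c3ccc(C)cc3)c12)[C@@]1(Nc2ccccc2C1=O)CNC | intermediate
16 | (R)-N-{[2-(7-methoxy-5-(methoxymethoxy)-1-tosylindol-4-yl)-3-oxoindolin-2-yl]methyl}-N-methylacetamide | COc1cc(OCOC)c(c2ccn(S(=O)(=O)c3ccc(C)cc3)c12)[C@@]1(Nc2ccccc2C1=O)CN(C)C(C)=O | intermediate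
17 | tert-butyl (R)-2-[7-methoxy-5-(methoxymethoxy)-1-tosylindol-4-yl]-2-[(N-methylacetamido)methyl]-3-oxoindoline-1-carboxylate (key-step precursor) | COc1cc(OCOC)c(c2ccn(S(=O)(=O)c3ccc(C)cc3)c12)[C@@]1(N(C(=O)OC(C)(C)C)c2ccccc2C1=O)CN(C)C(C)=O | intermediate
18 | (4aS,9aR)-N9-Boc 4a-hydroxy-2-methyl-3-oxo-hexahydro-β-carboline carrying the 7-methoxy-5-(methoxymethoxy)-1-tosylindol-4-yl group at C9a, OH cis to the aryl group (aldol carbinol) | COc1cc(OCOC)c(c2ccn(S(=O)(=O)c3ccc(C)cc3)c12)[C@@]12CN(C)C(=O)C[C@]1(O)c1ccccc1N2C(=O)OC(C)(C)C | intermediate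
19 | 9a-(5-hydroxy-7-methoxy-1-tosylindol-4-yl)-2-methyl-1,2,9,9a-tetrahydro-β-carbolin-3-one, C4=C4a unsaturated, C9a configuration unchanged (unsaturated lactam phenol) | COc1cc(O)c(c2ccn(S(=O)(=O)c3ccc(C)cc3)c12)[C@@]12CN(C)C(=O)C=C1c1ccccc1N2 | intermediate
20 | (4aS,9aR)-hexacyclic lactam: 2-methyl-3-oxo core, N9–H, dihydrofuran closed from C4a to O5' of the 7'-methoxy-1'-tosylindole bound through C4' to C9a | COc1cc2c(c3ccn(S(=O)(=O)c4ccc(C)cc4)c13)[C@@]13CN(C)C(=O)C[C@]1(O2)c1ccccc1N3 | intermediate
21 | (4aS,9aR)-hexacyclic N2-methylpiperidine, N1'-tosyl | COc1cc2c(c3ccn(S(=O)(=O)c4ccc(C)cc4)c13)[C@@]13CN(C)CC[C@]1(O2)c1ccccc1N3 | intermediate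
22 | (4aS,9aR)-hexacyclic N2-methylpiperidine with free indole N1'–H | COc1cc2c(c3cc[nH]c13)[C@@]13CN(C)CC[C@]1(O2)c1ccccc1N3 | intermediate
23 | (4aS,9aR)-hexacycle bearing the 3'-[(dimethylamino)methyl] group | COc1cc2c(c3c(CN(C)C)c[nH]c13)[C@@]13CN(C)CC[C@]1(O2)c1ccccc1N3 | target

Total step count: 15. Longest linear sequence: 15 steps (1 → 23); 6 enters at step 5 and 10 at step 7.

Steps most likely to fail

1. Step 12. The enolisation may be too unfavourable, so that the ketone is simply returned. In the acid stage the benzylic cation may be diverted by a 1,2-aryl shift from C9a or by lasting capture by methanol before the phenol is free. The fallback replaces the aldol by an olefination with the same bond set and sets out from amine 15. Acylation with diethylphosphonoacetic acid (EDC·HCl, HOBt, CH2Cl2) would give the phosphonoacetamide F1. Boc2O and DMAP would give the N9-Boc phosphonoacetamide F2. NaH in THF would then close the piperidinone by intramolecular Horner–Wadsworth–Emmons olefination of the ketone to the N9-Boc unsaturated lactam F3. Methanolic HCl would remove MOM and Boc and effect the oxa-Michael closure, coming back to the route at 20.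

2. Step 7. Addition may be slow and the two faces poorly discriminated, because the ketimine carbon is shielded by an aryl group substituted at both ortho positions. The fallback sets out from ketimine 9. An aza-Henry reaction with nitromethane as solvent and Et3N as achiral base would give the racemic nitromethyl indolinone F4. Its enantiomers would be separated by preparative chromatography on a chiral stationary phase, coming back to the route at 11.

3. Step 5. Protodeboronation of the 2-indolylboronic acid may outrun transmetalation onto the hindered arylpalladium bromide. The fallback builds the second indole ring instead of coupling it and sets out from bromide 5. Copper-free Sonogashira coupling with 2-ethynylaniline (PdCl2(MeCN)2, XPhos, Cs2CO3, MeCN, 80 °C) would give the 2-(arylethynyl)aniline F5. 5-endo-dig hydroamination (CuI, DMF, 100 °C) would then close the indole, coming back to the route at 8.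

Further compounds
F1 | step 12 | diethyl (R)-{2-[({2-[7-methoxy-5-(methoxymethoxy)-1-tosylindol-4-yl]-3-oxoindolin-2-yl}methyl)(methyl)amino]-2-oxoethyl}phosphonate | COc1cc(OCOC)c(c2ccn(S(=O)(=O)c3ccc(C)cc3)c12)[C@@]1(Nc2ccccc2C1=O)CN(C)C(=O)CP(=O)(OCC)OCC
F2 | step 12 | N9-Boc derivative of F1 | COc1cc(OCOC)c(c2ccn(S(=O)(=O)c3ccc(C)cc3)c12)[C@@]1(N(C(=O)OC(C)(C)C)c2ccccc2C1=O)CN(C)C(=O)CP(=O)(OCC)OCC
F3 | step 12 | N9-Boc C4=C4a unsaturated lactam with MOM-protected phenol | COc1cc(OCOC)c(c2ccn(S(=O)(=O)c3ccc(C)cc3)c12)[C@@]12CN(C)C(=O)C=C1c1ccccc1N2C(=O)OC(C)(C)C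
F4 | step 7 | racemic 2-[7-methoxy-5-(methoxymethoxy)-1-tosylindol-4-yl]-2-(nitromethyl)indolin-3-one | COc1cc(OCOC)c(c2ccn(S(=O)(=O)c3ccc(C)cc3)c12)C1(Nc2ccccc2C1=O)C[N+](=O)[O-]
F5 | step 5 | 2-{[7-methoxy-5-(methoxymethoxy)-1-tosylindol-4-yl]ethynyl}aniline | COc1cc(OCOC)c(C#Cc2ccccc2N)c2ccn(S(=O)(=O)c3ccc(C)cc3)c12
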